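## Retrosynthetic overview

1. Target 23 ⇐ dimethyl ester 22 (double S-demethylation) ⇐ keto alkyne 21 by SmI2 ketyl–alkyne 5-exo-dig closure of ring D (C13–C16; sets the C13 carbinol and the exo-methylene).
2. 21 ⇐ aldehyde 19 ⇐ enone aldehyde 18 by amine-catalysed 5-exo Michael addition (ring B, C6–C8, quaternary C8).
3. 18 ⇐ ring A ketone 10 + 3-ethoxycyclohexenone + propargyl bromide: Stork–Danheiser aldol (C9–C10) whose alkoxide is trapped as the 19,10-lactone, then propargyl addition and carbonyl transposition.
4. 10 ⇐ 9 ⇐ γ-keto enal 8 by enantioselective iminium-catalysed 6-exo Michael cyclisation (ring A, C4–C5, first stereocentre C5) ⇐ furan oxidation of 6 ⇐ furan, 1-bromo-3-chloropropane, dimethyl malonate.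
5. Ring order: A, then the lactone with ring C attached, then B, then D.

Assumption: locants C1–C19 are gibberellane locants (ring A = C1–C5 and C10; ring B = C5, C6, C8, C9, C10; ring C = C8, C9, C11–C14; ring D = C8, C13–C16; C7 and C18 are carboxyl carbons, C19 is the lactone carbonyl). The SMILES strings define configuration. The final product is called "the target gibberellin". The route is a proposal and has not been run.

## Route

Step 1
Reactants: 1 furan; 2 1-bromo-3-chloropropane
Product: 4 2-(3-chloropropyl)furan, via 2-furyllithium 3 (not isolated)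
Conditions: n-BuLi, THF, 0 °C; then 2, −78 °C → rt
Reagents that add atoms: none
Why: α-Lithiation of furan followed by SN2 alkylation at the bromide end of the dihalide (the chloride is far less reactive) gives the 2-alkylfuran that carries C1–C3 and masks C10 together with C5–C7.

Step 2
Reactants: 4 2-(3-chloropropyl)furan; 5 dimethyl malonate
Product: 6 dimethyl 2-[3-(furan-2-yl)propyl]propanedioate
Conditions: 5 (3 equiv), K2CO3, NaI (10 mol%), DMF, 70 °C
Reagents that add atoms: none
Why: Malonate C-alkylation (SN2 assisted by in situ Finkelstein exchange), run in excess malonate to suppress dialkylation, installs C4 together with both future carboxyl carbons C18 and C19.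

Step 3
Reactants: 6 dimethyl 2-[3-(furan-2-yl)propyl]propanedioate
Product: 8 dimethyl 2-[(5E)-4,7-dioxohept-5-en-1-yl]propanedioate, via (5Z)-keto enal 7 (not isolated)
Conditions: NBS, NaHCO3, acetone/H2O 9:1, −20 °C; then pyridine, 0 °C, short
Reagents that add atoms: water, O
Why: Oxidative furan ring opening (bromohydroxylation of the electron-rich 2-alkylfuran by NBS in water, then collapse to the cis-enedione) unmasks the γ-keto enal much faster than the malonate C–H reacts, and pyridine isomerises the cis alkene to the trans alkene.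

Step 4
Reactants: 8 dimethyl 2-[(5E)-4,7-dioxohept-5-en-1-yl]propanedioate
Product: 9 dimethyl (2R)-3-oxo-2-(2-oxoethyl)cyclohexane-1,1-dicarboxylate
Conditions: (S)-α,α-bis[3,5-bis(trifluoromethyl)phenyl]prolinol trimethylsilyl ether (10 mol%), PhCO2H (10 mol%), toluene, −20 °C
Reagents that add atoms: none
Why: Proposed new method: the (S)-diarylprolinol silyl ether condenses with the aldehyde to an E-iminium ion whose electrophilic site is C5 (β to the iminium, α to the ketone), the tethered malonate can reach only this carbon in a 6-exo-trig mode (attack at C6 would be 7-endo) and adds on the face opposite the CAr2OSiMe3 group, which by the usual shielding model gives (R)-C5 and closes ring A, the closest known reactions being the intermolecular Jørgensen–Hayashi malonate–enal Michael addition and amine-catalysed intramolecular Michael cyclisations, neither shown so far for a malonate tethered to a γ-keto enal.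

Step 5
Reactants: 9 dimethyl (2R)-3-oxo-2-(2-oxoethyl)cyclohexane-1,1-dicarboxylate
Product: 10 dimethyl (2R)-2-(1,3-dioxolan-2-ylmethyl)-3-oxocyclohexane-1,1-dicarboxylate
Conditions: TMSOCH2CH2OTMS, TMSOTf (5 mol%), CH2Cl2, −78 °C
Reagents that add atoms: 1,2-bis(trimethylsilyloxy)ethane, C[Si](C)(C)OCCO[Si](C)(C)C
Why: Noyori acetalisation under aprotic conditions at −78 °C protects the aldehyde much faster than the hindered ketone and avoids the protic acid and heat that would enolise C5 or dehydrate the 1,4-keto aldehyde to a furan.

Step 6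
Reactants: 10 dimethyl (2R)-2-(1,3-dioxolan-2-ylmethyl)-3-oxocyclohexane-1,1-dicarboxylate; 11 3-ethoxycyclohex-2-en-1-one
Product: 14 methyl (1R,5S,8R)-8-(1,3-dioxolan-2-ylmethyl)-5-[(1S)-4-ethoxy-2-oxocyclohex-3-en-1-yl]-7-oxo-6-oxabicyclo[3.2.1]octane-1-carboxylate, via lithium 5-ethoxycyclohexa-1,5-dien-1-olate 12 (not isolated), via lithium aldolate 13 (not isolated)
Conditions: 11, LDA, THF, −78 °C; add 10, −78 → −20 °C; AcOH quench
Reagents that add atoms: none
Why: The kinetic Stork–Danheiser enolate adds to the ring A ketone (aldol addition) from the equatorial direction, anti to the C5 side chain and away from the axial C4 ester, so the alkoxide is axial and 1,3-syn to that ester and lactonises at once, which makes the aldol irreversible, sets C10, differentiates the two C4 esters (sets C4) and, through a Zimmerman–Traxler chair that keeps the bulky C5 flank equatorial next to the enolate hydrogen, sets C9.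

Step 7
Reactants: 14 the lactone from step 6; 15 propargyl bromide
Product: 18 methyl (1R,5R,8R)-7-oxo-8-(2-oxoethyl)-5-[(1R)-4-oxo-2-(prop-2-yn-1-yl)cyclohex-2-en-1-yl]-6-oxabicyclo[3.2.1]octane-1-carboxylate, via allenylmagnesium bromide 16 (not isolated), via bromomagnesium alkoxide 17 (not isolated)
Conditions: 15, Mg, HgCl2 (1 mol%), Et2O, 0 °C; add to 14, THF, −78 °C; then 2 M HCl, THF, 0 °C → rt
Reagents that add atoms: water, O
Why: The allenyl Grignard reagent adds by SE2' to the vinylogous-ester carbonyl (the neopentyl ester and bridged lactone are slower at −78 °C) and aqueous acid then completes the Stork–Danheiser 1,3-carbonyl transposition to the 3-propargyl enone and cleaves the dioxolane in the same flask, with C9 untouched as the γ-carbon.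

Step 8
Reactants: 18 the enone aldehyde from step 7
Product: 19 (4R,5R,6S,8S,9R,10R) tricyclic keto aldehyde: rings A, B and C with the 19,10-lactone, C18 methyl ester, C6 formyl group (C7), C13 ketone and C8 propargyl group (C15–C17)
Conditions: pyrrolidine (30 mol%), AcOH (30 mol%), CH2Cl2, 0 °C → rt
Reagents that add atoms: none
Why: Only the aldehyde condenses with pyrrolidine, and the enamine carbon C6 adds to the enone β-carbon C8 in a 5-exo-trig intramolecular Michael addition on the face of ring C that carries C10, so rings B and C are cis-fused and the all-carbon centre C8 is set, while C6 equilibrates through the enamine to the isomer whose formyl group is trans to C4.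

Step 9
Reactants: 19 the keto aldehyde from step 8
Product: 21 (4R,5R,6S,8S,9R,10R) keto alkyne dimethyl ester (C7 and C18 methyl esters, 19,10-lactone, C13 ketone, C8 propargyl), via carboxylic acid 20 (not isolated)
Conditions: NaClO2, NaH2PO4, 2-methyl-2-butene, t-BuOH/H2O, 0 °C; crude acid then MeI, K2CO3, DMF, rt
Reagents that add atoms: sodium chlorite, [Na+].[O-]Cl=O; iodomethane, CI
Why: Pinnick oxidation converts the aldehyde into the acid without epimerising C6 or touching the ketone and alkyne, and O-methylation of the crude carboxylate keeps an acidic proton out of the samarium step.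

Step 10
Reactants: 21 the keto alkyne dimethyl ester from step 9
Product: 22 dimethyl ester of the target gibberellin (4R,5R,6S,8S,9R,10R,13S)
Conditions: SmI2 (4 equiv), HMPA (16 equiv), t-BuOH (3 equiv), THF, −20 → 0 °C
Reagents that add atoms: none
Why: SmI2 with HMPA reduces the C13 ketone to a ketyl that adds 5-exo-dig to the axial propargyl alkyne (ketyl–alkyne radical cyclisation), the vinyl radical is reduced and protonated to the exocyclic methylene, and the one-carbon bridge forces the configuration of the C13 carbinol.

Step 11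
Reactants: 22 dimethyl ester of the target gibberellin
Product: 23 the target gibberellin (free 7,18-diacid)
Conditions: LiSPr (6 equiv), HMPA, 0 °C → rt; then 1 M HCl to pH 3
Reagents that add atoms: none
Why: Thiolate SN2 dealkylation at the methyl carbons cleaves both hindered methyl esters without opening the tertiary-alkyl lactone or rearranging the acid-sensitive allylic tertiary alcohol.

## Compound list

1 | furan | c1ccoc1 | starting material
2 | 1-bromo-3-chloropropane | ClCCCBr | starting material
3 | 2-furyllithium | [Li]c1ccco1 | intermediate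
4 | 2-(3-chloropropyl)furan | ClCCCc1ccco1 | intermediate
5 | dimethyl malonate | COC(=O)CC(=O)OC | starting material
6 | dimethyl 2-[3-(furan-2-yl)propyl]propanedioate | COC(=O)C(CCCc1ccco1)C(=O)OC | intermediate
7 | dimethyl 2-[(5Z)-4,7-dioxohept-5-en-1-yl]propanedioate | COC(=O)C(CCCC(=O)/C=C\C=O)C(=O)OC | intermediate
8 | dimethyl 2-[(5E)-4,7-dioxohept-5-en-1-yl]propanedioate | COC(=O)C(CCCC(=O)/C=C/C=O)C(=O)OC | intermediate
9 | dimethyl (2R)-3-oxo-2-(2-oxoethyl)cyclohexane-1,1-dicarboxylate | O=CC[C@H]1C(=O)CCCC1(C(=O)OC)C(=O)OC | intermediate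
10 | dimethyl (2R)-2-(1,3-dioxolan-2-ylmethyl)-3-oxocyclohexane-1,1-dicarboxylate | O1CCOC1C[C@H]2C(=O)CCCC2(C(=O)OC)C(=O)OC | intermediate
11 | 3-ethoxycyclohex-2-en-1-one | CCOC1=CC(=O)CCC1 | starting material
12 | lithium 5-ethoxycyclohexa-1,5-dien-1-olate | CCOC1=CC(O[Li])=CCC1 | intermediate
13 | lithium alkoxide of dimethyl (2R,3S)-2-(1,3-dioxolan-2-ylmethyl)-3-[(1S)-4-ethoxy-2-oxocyclohex-3-en-1-yl]-3-hydroxycyclohexane-1,1-dicarboxylate | CCOC1=CC(=O)[C@@H](CC1)[C@]2(O[Li])CCCC(C(=O)OC)(C(=O)OC)[C@H]2CC3OCCO3 | intermediate
14 | methyl (1R,5S,8R)-8-(1,3-dioxolan-2-ylmethyl)-5-[(1S)-4-ethoxy-2-oxocyclohex-3-en-1-yl]-7-oxo-6-oxabicyclo[3.2.1]octane-1-carboxylate | CCOC1=CC(=O)[C@@H](CC1)[C@@]23CCC[C@@](C(=O)OC)(C(=O)O2)[C@H]3CC4OCCO4 | intermediate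
15 | propargyl bromide (3-bromoprop-1-yne) | C#CCBr | starting material
16 | allenylmagnesium bromide | C=C=C[Mg]Br | intermediate
17 | bromomagnesium alkoxide from addition of 16 to the ring C carbonyl of 14 (both epimers at the new carbinol carbon C8; other centres as in 14) | CCOC1=CC(O[Mg]Br)(CC#C)[C@@H](CC1)[C@@]23CCC[C@@](C(=O)OC)(C(=O)O2)[C@H]3CC4OCCO4 | intermediate
18 | methyl (1R,5R,8R)-7-oxo-8-(2-oxoethyl)-5-[(1R)-4-oxo-2-(prop-2-yn-1-yl)cyclohex-2-en-1-yl]-6-oxabicyclo[3.2.1]octane-1-carboxylate | O=C1C=C(CC#C)[C@@H](CC1)[C@@]23CCC[C@@](C(=O)OC)(C(=O)O2)[C@H]3CC=O | intermediate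
19 | (4R,5R,6S,8S,9R,10R) tricyclic keto aldehyde: 19,10-lactone, C18 methyl ester, C6 formyl, C13 ketone, C8 propargyl | C#CC[C@]12CC(=O)CC[C@H]1[C@@]34CCC[C@@](C(=O)OC)(C(=O)O3)[C@H]4[C@@H]2C=O | intermediate
20 | (4R,5R,6S,8S,9R,10R) tricyclic keto acid: as 19 but C7 is a carboxylic acid | C#CC[C@]12CC(=O)CC[C@H]1[C@@]34CCC[C@@](C(=O)OC)(C(=O)O3)[C@H]4[C@@H]2C(=O)O | intermediate
21 | (4R,5R,6S,8S,9R,10R) tricyclic keto alkyne dimethyl ester: as 19 but C7 is a methyl ester | C#CC[C@]12CC(=O)CC[C@H]1[C@@]34CCC[C@@](C(=O)OC)(C(=O)O3)[C@H]4[C@@H]2C(=O)OC | intermediate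
22 | dimethyl ester of the target gibberellin: (4R,5R,6S,8S,9R,10R,13S) 7,18-dimethyl ester with the 19,10-lactone, 13-hydroxyl and 16-ene | C=C1C[C@]23C[C@@]1(O)CC[C@H]2[C@@]12CCC[C@@](C(=O)OC)(C(=O)O1)[C@H]2[C@@H]3C(=O)OC | intermediate
23 | target gibberellin: (4R,5R,6S,8S,9R,10R,13S)-10,13-dihydroxy-20-norgibberell-16-ene-7,18,19-trioic acid 19,10-lactone | C=C1C[C@]23C[C@@]1(O)CC[C@H]2[C@@]12CCC[C@@](C(=O)O)(C(=O)O1)[C@H]2[C@@H]3C(=O)O | target

## Step count and risks

Total step count: 11. Longest linear sequence: 11 steps (furan 1 to the target gibberellin 23); dimethyl malonate 5, enone 11 and propargyl bromide 15 enter directly.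

**Step 4 (proposed new step).** The likely failures are a racemic background cyclisation of 8 (the malonate is tethered to a very electrophilic ene-dicarbonyl, and some may already cyclise during the pyridine stage of step 3) and erosion at C5, which is α to the ketone until step 6. If the sense of induction is opposite to the shielding model, the (R)-catalyst is used. The fallback uses known chemistry and removes the tether, so no uncatalysed ring closure is possible. It sets out from 4 and 5 and returns at 10. The same NBS oxidation applied to 4 gives (2E)-7-chloro-4-oxohept-2-enal F1. The established intermolecular Jørgensen–Hayashi addition of dimethyl malonate 5 to this enal (same (S)-catalyst, PhCO2H, EtOH, 0 °C) gives dimethyl 2-[(3R)-7-chloro-1,4-dioxoheptan-3-yl]propanedioate F2. Noyori acetalisation as in step 5 gives dimethyl 2-[(2R)-6-chloro-1-(1,3-dioxolan-2-yl)-3-oxohexan-2-yl]propanedioate F3. Ordinary malonate C-alkylation (K2CO3, NaI, DMF, 50 °C) then closes ring A at C3–C4 and delivers 10.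

**Step 6.** The ketone of 10 is hindered and enolisable, so the lithium enolate may act as a base (which would also racemise C5) or the aldolate may revert before it lactonises. The fallback replaces the base-mediated aldol by a reductive Reformatsky-type coupling. It sets out from 11 and 10 and returns at 14. Enone 11 is brominated at the α'-carbon (LDA, THF, −78 °C; then NBS) to give racemic 6-bromo-3-ethoxycyclohex-2-en-1-one F4. SmI2 (2 equiv, THF, −78 °C) added to a mixture of this bromide and 10 generates the same enolate as an oxophilic, weakly basic samarium enolate, which adds to the ketone; the samarium alkoxide lactonises on warming to give 14.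

**Step 8.** The enamine has to attack a β,β-disubstituted enone and build a quaternary carbon; it may be too slow, and side reactions (aldol between C12 and C7, loss of the lactone by vinylogous elimination) may take over. The fallback switches to a radical ring closure, which is far less sensitive to steric crowding. It sets out from 18 and returns at 19. Amine-catalysed α-selenenylation of the aldehyde (N-(phenylseleno)phthalimide, pyrrolidine 20 mol%, CH2Cl2, 0 °C) gives the α-phenylselanyl aldehyde F5 as a mixture of C6 epimers. Slow addition of Bu3SnH and AIBN in benzene at 80 °C generates the α-formyl radical, which closes ring B by 5-exo-trig addition to C8 of the enone, again on the face that carries C10. Brief exposure to pyrrolidine and AcOH equilibrates C6 and gives 19.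

Further compounds
F1 | step 4 | (2E)-7-chloro-4-oxohept-2-enal | O=C/C=C/C(=O)CCCCl
F2 | step 4 | dimethyl 2-[(3R)-7-chloro-1,4-dioxoheptan-3-yl]propanedioate | O=CC[C@@H](C(=O)CCCCl)C(C(=O)OC)C(=O)OC
F3 | step 4 | dimethyl 2-[(2R)-6-chloro-1-(1,3-dioxolan-2-yl)-3-oxohexan-2-yl]propanedioate | O1CCOC1C[C@@H](C(=O)CCCCl)C(C(=O)OC)C(=O)OC
F4 | step 6 | 6-bromo-3-ethoxycyclohex-2-en-1-one (racemic) | CCOC1=CC(=O)C(Br)CC1
F5 | step 8 | methyl (1R,5R,8R)-7-oxo-8-[2-oxo-1-(phenylselanyl)ethyl]-5-[(1R)-4-oxo-2-(prop-2-yn-1-yl)cyclohex-2-en-1-yl]-6-oxabicyclo[3.2.1]octane-1-carboxylate (both epimers at the selenium-bearing carbon) | O=C1C=C(CC#C)[C@@H](CC1)[C@@]23CCC[C@@](C(=O)OC)(C(=O)O2)[C@H]3C([Se]c4ccccc4)C=O
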